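**Retrosynthetic overview**
1. The target is the linear trimer of eugenol in which each phenol oxygen is bonded to C6 of the next unit. No ring is built in the route: rings A and C come from eugenol, ring B from 2-bromo-6-methoxyphenol.
2. Last bond: O(ring B)–C6(ring C), cut to dehydrodieugenol B plus eugenol, joined by an aerobic copper-catalysed dehydrogenative C–H/O–H coupling (new).
3. Dehydrodieugenol B comes from its O-allyl isomer by para-Claisen rearrangement; the O-allyl group first protects the ring B phenol and then becomes the ring B C-allyl group.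
4. That allyl ether comes from eugenol and allyl 2-bromo-6-methoxyphenyl ether by Ullmann C–O coupling (ring A–O–ring B); the bromide comes from 2-bromo-6-methoxyphenol by O-allylation.

Assumption: the target has no stereocentre and its diaryl ether bonds rotate freely, so it is achiral and "the single enantiomer" is simply the one compound drawn; no stereocontrol is needed.

**Route**

Step 1
Reactants: 1 2-bromo-6-methoxyphenol
Product: 2 2-(allyloxy)-1-bromo-3-methoxybenzene
Conditions: allyl bromide (1.2 equiv), K2CO3 (1.5 equiv), acetone, reflux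
Reagents that add atoms: allyl bromide, C=CCBr
Why: Williamson ether synthesis, in which the phenoxide of 1 displaces bromide from allyl bromide by an SN2 reaction; no stereocentre is formed.

Step 2
Reactants: 2 2-(allyloxy)-1-bromo-3-methoxybenzene; 3 eugenol (4-allyl-2-methoxyphenol)
Product: 4 2-(allyloxy)-1-(4-allyl-2-methoxyphenoxy)-3-methoxybenzene
Conditions: CuI (10 mol%), N,N-dimethylglycine hydrochloride (30 mol%), Cs2CO3 (2 equiv), 1,4-dioxane, 100 °C, Ar
Reagents that add atoms: none
Why: Ullmann-type diaryl ether synthesis, in which the amino-acid ligand lets monovalent copper couple the ortho-substituted, electron-rich aryl bromide with the caesium phenoxide of eugenol, while carbonate in dioxane is too weak a base to move the allyl double bonds; no stereocentre is formed.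

Step 3
Reactants: 4 2-(allyloxy)-1-(4-allyl-2-methoxyphenoxy)-3-methoxybenzene
Product: 8 dehydrodieugenol B (4-allyl-2-(4-allyl-2-methoxyphenoxy)-6-methoxyphenol), via methoxy-side ortho-dienone 5 (not isolated), via aryloxy-side ortho-dienone 6 (not isolated), via para-dienone 7 (not isolated)
Conditions: PhNEt2, 195 °C, sealed tube, Ar
Reagents that add atoms: none
Why: Aromatic para-Claisen rearrangement: both ortho positions are blocked, so the first [3,3] shift to either oxygen-bearing ortho carbon (5 or 6) is followed by a Cope [3,3] shift to the para carbon (7) and enolisation to the phenol, and the transient stereocentres of the dienones vanish on aromatisation.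

Step 4
Reactants: 8 dehydrodieugenol B; 3 eugenol
Product: 10 4-allyl-2-[4-allyl-2-(4-allyl-2-methoxyphenoxy)-6-methoxyphenoxy]-6-methoxyphenol (target), via coupled dienone 9 (not isolated)
Conditions: 3 (1 equiv) added over 12 h to 8 (3 equiv, excess recovered), CuCl2 (5 mol%), 1,4,7-triisopropyl-1,4,7-triazacyclononane (5 mol%), 2,6-diphenylpyridine (0.5 equiv), O2 (1 atm), toluene, 40 °C
Reagents that add atoms: none
Why: Proposed new method: a catalyst-controlled aerobic cross-dehydrogenative ortho C–H aryloxylation of one phenol by another; the peroxo-bridged dicopper species formed from the triazacyclononane–copper chloride and O2 converts both phenols into copper-bound phenoxyl radicals (divalent copper phenoxide in resonance with monovalent copper phenoxyl); the radical of 8, the more easily oxidised 2,6-dioxygenated partner, has both ortho carbons and the para carbon substituted and can form a lasting bond only through oxygen, whereas C6 is the only unsubstituted spin-bearing carbon of the radical of 3, so O–C6 union gives dienone 9, whose enolisation to 10 makes the coupling irreversible (unions at substituted carbons give quinol ethers that revert); keeping the radicals on copper should suppress the C6–C6 biaryl coupling and benzylic hydrogen loss typical of free eugenol radicals, C–O self-coupling of 3 only makes more 8, and excess 8 with slow addition of 3 holds back the tetramer; closest known reaction types are the copper–amine aerobic C–O oxidative coupling of phenols to poly(phenylene oxide)s (including the triazacyclononane–copper "radical-controlled" variant), the dehydrogenative ortho C–N coupling of phenols with phenothiazines and the 4-O-5 radical coupling of lignin; no stereocentre remains.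

**Compound list**
1 | 2-bromo-6-methoxyphenol | COc1cccc(Br)c1O | starting material
2 | 2-(allyloxy)-1-bromo-3-methoxybenzene | C=CCOc1c(Br)cccc1OC | intermediate
3 | eugenol (4-allyl-2-methoxyphenol) | C=CCc1ccc(O)c(OC)c1 | starting material
4 | 2-(allyloxy)-1-(4-allyl-2-methoxyphenoxy)-3-methoxybenzene | C=CCOc1c(OC)cccc1Oc1ccc(CC=C)cc1OC | intermediate
5 | 6-allyl-2-(4-allyl-2-methoxyphenoxy)-6-methoxycyclohexa-2,4-dien-1-one (racemic, not isolated) | O=C1C(OC)(CC=C)C=CC=C1Oc1ccc(CC=C)cc1OC | intermediate
6 | 6-allyl-6-(4-allyl-2-methoxyphenoxy)-2-methoxycyclohexa-2,4-dien-1-one (racemic, not isolated) | O=C1C(OC)=CC=CC1(CC=C)Oc1ccc(CC=C)cc1OC | intermediate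
7 | 4-allyl-2-(4-allyl-2-methoxyphenoxy)-6-methoxycyclohexa-2,5-dien-1-one (racemic, not isolated) | O=C1C(OC)=CC(CC=C)C=C1Oc1ccc(CC=C)cc1OC | intermediate
8 | dehydrodieugenol B (4-allyl-2-(4-allyl-2-methoxyphenoxy)-6-methoxyphenol) | C=CCc1cc(OC)c(O)c(Oc2ccc(CC=C)cc2OC)c1 | intermediate
9 | 4-allyl-6-[4-allyl-2-(4-allyl-2-methoxyphenoxy)-6-methoxyphenoxy]-2-methoxycyclohexa-2,4-dien-1-one (racemic, not isolated) | O=C1C(OC)=CC(CC=C)=CC1Oc1c(OC)cc(CC=C)cc1Oc1ccc(CC=C)cc1OC | intermediate
10 | 4-allyl-2-[4-allyl-2-(4-allyl-2-methoxyphenoxy)-6-methoxyphenoxy]-6-methoxyphenol (achiral) | C=CCc1ccc(Oc2cc(CC=C)cc(OC)c2Oc2cc(CC=C)cc(OC)c2O)c(OC)c1 | target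

**Step count**
Total steps: 4. Longest linear sequence: 4 steps (1 → 2 → 4 → 8 → 10).

**Three steps most likely to fail, with fallbacks**

Step 4 (the proposed new coupling). It may give the C6–C6 biaryl of eugenol, quinone methides by loss of a benzylic hydrogen, ortho-quinones by oxygen transfer from the copper–dioxygen species, or higher oligomers from further coupling of 10. The fallback uses only known chemistry, sets out from 8 and comes back to the route at 10. Phenol 8 is coupled with bromide 2 under Ullmann conditions for hindered phenols (CuI, picolinic acid, K3PO4, DMSO, 90 °C) to give 2-(allyloxy)-1-[4-allyl-2-(4-allyl-2-methoxyphenoxy)-6-methoxyphenoxy]-3-methoxybenzene F1. Heating this in PhNEt2 at 195 °C brings about the para-Claisen rearrangement through the methoxy-side ortho-dienone F2, the aryloxy-side ortho-dienone F3 and the para-dienone F4, none isolated, and enolisation gives 10.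

Step 2 (Ullmann coupling of an electron-rich, ortho-alkoxy aryl bromide with an ortho-substituted phenol). It may stall or give reduced arene. The fallback replaces the aryl halide coupling by a room-temperature oxidative coupling of an arylboron compound; it sets out from 2 and comes back at 4. Bromide 2 is treated with n-BuLi in THF at −78 °C in the presence of B(OiPr)3 and worked up with aqueous NH4Cl to give [2-(allyloxy)-3-methoxyphenyl]boronic acid F5. This is joined to eugenol 3 by a Chan–Lam coupling (Cu(OAc)2, pyridine, 4 Å molecular sieves, CH2Cl2, air, room temperature) to give 4.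

Step 3 (para-Claisen rearrangement at 195 °C). The ortho-dienones may fragment or the allyl groups may isomerise at this temperature. The fallback avoids the rearrangement by carrying the C-allyl group of ring B in from eugenol; it sets out from 3 and comes back at 8. Eugenol 3 is brominated ortho to the hydroxyl (NBS, catalytic iPr2NH, CH2Cl2, 0 °C) to give 6-bromoeugenol F6 (4-allyl-2-bromo-6-methoxyphenol). Protection (MOMCl, iPr2NEt, CH2Cl2) gives 5-allyl-1-bromo-3-methoxy-2-(methoxymethoxy)benzene F7. Ullmann coupling with a second portion of 3 (CuI, N,N-dimethylglycine hydrochloride, Cs2CO3, dioxane, 100 °C) gives the methoxymethyl ether of dehydrodieugenol B F8, and HCl in MeOH at 40 °C releases 8.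

**Further compounds**
F1 | step 4 | 2-(allyloxy)-1-[4-allyl-2-(4-allyl-2-methoxyphenoxy)-6-methoxyphenoxy]-3-methoxybenzene | C=CCOc1c(OC)cccc1Oc1c(OC)cc(CC=C)cc1Oc1ccc(CC=C)cc1OC
F2 | step 4 | 6-allyl-2-[4-allyl-2-(4-allyl-2-methoxyphenoxy)-6-methoxyphenoxy]-6-methoxycyclohexa-2,4-dien-1-one (racemic) | O=C1C(OC)(CC=C)C=CC=C1Oc1c(OC)cc(CC=C)cc1Oc1ccc(CC=C)cc1OC
F3 | step 4 | 6-allyl-6-[4-allyl-2-(4-allyl-2-methoxyphenoxy)-6-methoxyphenoxy]-2-methoxycyclohexa-2,4-dien-1-one (racemic) | O=C1C(OC)=CC=CC1(CC=C)Oc1c(OC)cc(CC=C)cc1Oc1ccc(CC=C)cc1OC
F4 | step 4 | 4-allyl-2-[4-allyl-2-(4-allyl-2-methoxyphenoxy)-6-methoxyphenoxy]-6-methoxycyclohexa-2,5-dien-1-one (racemic) | O=C1C(OC)=CC(CC=C)C=C1Oc1c(OC)cc(CC=C)cc1Oc1ccc(CC=C)cc1OC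
F5 | step 2 | [2-(allyloxy)-3-methoxyphenyl]boronic acid | C=CCOc1c(OC)cccc1B(O)O
F6 | step 3 | 6-bromoeugenol (4-allyl-2-bromo-6-methoxyphenol) | C=CCc1cc(Br)c(O)c(OC)c1
F7 | step 3 | 5-allyl-1-bromo-3-methoxy-2-(methoxymethoxy)benzene | C=CCc1cc(Br)c(OCOC)c(OC)c1
F8 | step 3 | 5-allyl-1-(4-allyl-2-methoxyphenoxy)-3-methoxy-2-(methoxymethoxy)benzene | C=CCc1cc(OC)c(OCOC)c(Oc2ccc(CC=C)cc2OC)c1
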